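Count partner B first.

| flask | substrate | partner A | partner B | remark | time |
|---|---|---|---|---|---|
| alpha | 0.25 M | 0.95 equiv | 2.1 equiv (in portions, 3) | run made earlier; portions every 6.0 min |  |
| gamma | 0.25 M | 0.95 equiv | 3.3 equiv (in portions, 3) | run made earlier; portions every 6.0 min |  |
| beta | 0.50 M | 0.95 equiv | 1.5 equiv (in portions, 3) | run made earlier; portions every 6.0 min |  |
| flask | 0.25 M | 0.950 equiv | 1.50 equiv (in portions, 3) | the portions of partner B follow each other after 6.0 min, the first at the start | 6.0 h |

| run | time / h | target / % | substrate / % |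
|---|---|---|---|
| alpha | 0.200 | 9.2 | 70.1 |
| alpha | 0.500 | 19.7 | 30.5 |
| alpha | 1.00 | 14.0 | 13.5 |
| alpha | 1.50 | 10.3 | 7.7 |
| alpha | 2.00 | 9.1 | 4.7 |
| alpha | 3.00 | 7.8 | 3.1 |
| alpha | 4.00 | 7.2 | 0 |
| gamma | 0.200 | 14.6 | 51.7 |
| gamma | 0.500 | 19.3 | 6.8 |
| gamma | 1.00 | 13.3 | 0 |
| gamma | 1.50 | 10.9 | 0 |
| gamma | 2.00 | 8.8 | 0.1 |
| gamma | 3.00 | 7.8 | 0.1 |
| gamma | 4.00 | 7.9 | 0 |
| beta | 0.333 | 17.7 | 55.0 |
| beta | 0.833 | 15.9 | 43.9 |
| beta | 1.50 | 11.4 | 43.4 |
| beta | 2.50 | 8.9 | 42.3 |
| beta | 4.00 | 7.9 | 42.4 |

(standard deviation of a reading: 0.5 percentage points)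

- the reaction counts as stopped when no species that holds the substrate changes by six tenths of a point or more over the second half of the time

- the state of affairs at 6.0 h: stopped, and by what, or still going (it is still moving / forward and back rates have come level / the partner B has run out first / all of the substrate has reacted)
- amount of target at 6.0 h, in percent of the substrate charged

Beta's substrate levels off, reading 42.4% at 4.00 h, so 1.5 equiv of partner B consumed 57.6% of the substrate charged. That leaves 0.924 equiv of partner B spent elsewhere, close to the 0.95 equiv of partner A, so I reckon one partner B per substrate and one per partner A. Alpha fits: it has 2.1 equiv against the 1.95 equiv this asks, and its substrate reads 0% at 4.00 h.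

So I reckon that this flask has 0.550 equiv of free partner B, the charge of partner B less the charge of partner A. That is less than the substrate charge, so I take partner B as the limiting reagent and expect about 45.0% of the substrate to stay. For target I take beta's reading at the same equivalents, 7.9% at 4.00 h.

The forecast says that the partner B has run out first, with target at 7.5%, but on substrate we part: “B should run out with roughly 20-30% substrate left”.

At 6.0 h this flask shows that the partner B has run out first, with target at 7.59%, partner B at 0% of its charge and substrate at 42.5%, against the 45.0% reckoned from 0.550 equiv.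

    partner B + partner A → second intermediate (k = 1.40 M⁻¹ min⁻¹)
    target ⇌ isomer of the product (K = 2.50, k = 0.0180 min⁻¹)
    substrate + partner B → open intermediate (k = 0.290 M⁻¹ min⁻¹)
    open intermediate + second intermediate → target (k = 1.60 M⁻¹ min⁻¹)
    substrate → decomposition product (k = 5.10 × 10⁻⁵ min⁻¹)
    2 second intermediate → homo product (k = 2.50 M⁻¹ min⁻¹)

Now take the neighbouring flask with 6.00 equiv of partner B. Its free partner B is 5.05 equiv, more than the substrate charge, so the same reckoning has partner B outlast the substrate, with 67.5% of the partner B charge left. That neighbour ends with substrate, not partner B, gone: substrate at 0%, partner A at 0%, partner B at 67.5% and target at 7.68%.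

(Readings and results come from a simulation from invented constants; scatter was added.)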